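**Retrosynthetic overview**
1. Last operation: 2,4-dihydroxy-5-methyl-6-[(2R,3R)-3-silyloxybutan-2-yl]benzaldehyde is joined to (S)-4-hydroxy-6-(2-silyloxypropyl)-2-pyrone. Knoevenagel/translactonisation closes the coumarin lactone and opens the pyrone; acid then frees both alcohols and closes the dihydropyranone (enol-ether bond C6–O1) last.
2. Enabling feature: coumarin C2(=O)–C3 and pyranone C6–C5–C4(=O) are one 1,3,5-tricarbonyl chain, i.e. a ring-opened 4-hydroxy-2-pyrone. It is flanked by the phenol oxygen (coumarin O1) and by the carbinol oxygen on pyranone C2, which sits δ to C6. One temporary pyrone ring is therefore traded for both heterocycles.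
3. Aldehyde fragment: 1,3-bis(benzyloxy)-5-bromobenzene → formylation/deoxygenation (ring methyl) → aryl Grignard opening of (2R,3R)-2,3-epoxybutane (side-chain diad) → silylation, Rieche formylation, hydrogenolysis.
4. Pyrone fragment: methyl (S)-3-hydroxybutanoate (pyranone C2 stereocentre) → silyl ether → Weinreb amide → γ-acylation of the dioxinone dienolate → thermolysis through the acylketene.
5. Ring order: benzene ring bought; pyrone (temporary, step 10); coumarin lactone, then dihydropyranone, both in the last step.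

Key step: step 11

Remark: 1,3-bis(benzyloxy)-5-bromobenzene and enantiopure (2R,3R)-2,3-epoxybutane are taken as purchasable; phenols are carried as benzyl (Bn) ethers and alcohols as tert-butyldimethylsilyl (TBS) ethers, so that the phenols are freed by hydrogenolysis before the last step and the alcohols by acid within it.

**Route**

Step 1
Reactants: 1 1,3-bis(benzyloxy)-5-bromobenzene
Product: 2 2,4-bis(benzyloxy)-6-bromobenzaldehyde
Conditions: POCl3, DMF, 0 °C then 80 °C; then H2O
Reagents that add atoms: N,N-dimethylformamide CN(C)C=O; water O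
Why: Vilsmeier–Haack formylation, in which the chloroiminium ion attacks the position para to one benzyloxy group and ortho to the other (next to bromine) rather than the doubly flanked position between the two ethers, as is usual for 1-bromo-3,5-dialkoxybenzenes; the aldehyde placed here is the precursor of the ring methyl group.

Step 2
Reactants: 2 2,4-bis(benzyloxy)-6-bromobenzaldehyde
Product: 3 1,5-bis(benzyloxy)-3-bromo-2-methylbenzene
Conditions: Et3SiH, CF3CO2H, CH2Cl2, 0 °C to rt
Reagents that add atoms: none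
Why: Ionic hydrogenation (reductive deoxygenation) of an electron-rich benzaldehyde through the stabilised benzylic cation should give the methyl arene while aryl bromide and benzyl ethers stay intact at this temperature.

Step 3
Reactants: 3 1,5-bis(benzyloxy)-3-bromo-2-methylbenzene; 4 (2R,3R)-2,3-epoxybutane (trans-2,3-dimethyloxirane)
Product: 6 (2R,3R)-3-[3,5-bis(benzyloxy)-2-methylphenyl]butan-2-ol, via arylmagnesium bromide 5 (not isolated)
Conditions: Mg, THF, reflux; then CuBr·SMe2 (10 mol %), 4, −30 °C to rt; then H2O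
Reagents that add atoms: none
Why: Copper-catalysed SN2 opening of an epoxide by an aryl Grignard reagent, in which the C2-symmetric trans-epoxide offers two identical carbons, attack goes with inversion at the carbon that becomes benzylic and the carbinol carbon keeps its configuration, so the erythro (2R,3R) diad is set entirely by the (2R,3R) epoxide.

Step 4
Reactants: 6 (2R,3R)-3-[3,5-bis(benzyloxy)-2-methylphenyl]butan-2-ol
Product: 7 tert-butyl{[(2R,3R)-3-[3,5-bis(benzyloxy)-2-methylphenyl]butan-2-yl]oxy}dimethylsilane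
Conditions: TBSOTf, 2,6-lutidine, CH2Cl2, 0 °C
Reagents that add atoms: tert-butyldimethylsilyl trifluoromethanesulfonate CC(C)(C)[Si](C)(C)OS(=O)(=O)C(F)(F)F
Why: Silylation of a hindered secondary alcohol with a silyl triflate and a non-nucleophilic base masks the hydroxyl so that the later ortho aldehyde cannot close onto it as a lactol.

Step 5
Reactants: 7 tert-butyl{[(2R,3R)-3-[3,5-bis(benzyloxy)-2-methylphenyl]butan-2-yl]oxy}dimethylsilane
Product: 8 2,4-bis(benzyloxy)-6-[(2R,3R)-3-[(tert-butyldimethylsilyl)oxy]butan-2-yl]-5-methylbenzaldehyde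
Conditions: Cl2CHOMe, TiCl4, CH2Cl2, −78 to −40 °C; then H2O
Reagents that add atoms: dichloromethyl methyl ether COC(Cl)Cl; water O
Why: Rieche formylation (Friedel–Crafts attack of the methoxychlorocarbenium ion, then hydrolysis) should occur at the one free position that is para to a benzyloxy group, next to the side chain, in preference to the position between the two ethers, and the low temperature should spare the silyl and benzyl ethers.

Step 6
Reactants: 8 2,4-bis(benzyloxy)-6-[(2R,3R)-3-[(tert-butyldimethylsilyl)oxy]butan-2-yl]-5-methylbenzaldehyde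
Product: 9 6-[(2R,3R)-3-[(tert-butyldimethylsilyl)oxy]butan-2-yl]-2,4-dihydroxy-5-methylbenzaldehyde
Conditions: H2 (1 atm), Pd/C (10 wt %), EtOAc, rt
Reagents that add atoms: none
Why: Hydrogenolysis of the two aryl benzyl ethers over Pd/C should leave the hydrogen-bonded, electron-rich aldehyde and the alkyl silyl ether intact in neutral EtOAc when the reaction is stopped after uptake of two equivalents of H2.

Step 7
Reactants: 10 methyl (S)-3-hydroxybutanoate
Product: 11 methyl (3S)-3-[(tert-butyldimethylsilyl)oxy]butanoate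
Conditions: TBSCl, imidazole, DMF, rt
Reagents that add atoms: tert-butyldimethylsilyl chloride CC(C)(C)[Si](C)(C)Cl
Why: Standard imidazole-promoted silylation of a secondary alcohol protects the hydroxyl against the strong bases of steps 8 and 9 and does not involve the stereocentre.

Step 8
Reactants: 11 methyl (3S)-3-[(tert-butyldimethylsilyl)oxy]butanoate
Product: 12 (3S)-3-[(tert-butyldimethylsilyl)oxy]-N-methoxy-N-methylbutanamide
Conditions: MeNH(OMe)·HCl, i-PrMgCl, THF, −20 to 0 °C; then H2O
Reagents that add atoms: N,O-dimethylhydroxylamine hydrochloride CNOC.Cl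
Why: Direct ester-to-Weinreb-amide conversion by the chloromagnesium amide of N,O-dimethylhydroxylamine (acyl substitution) should proceed at low temperature without β-elimination of the silyloxy group.

Step 9
Reactants: 13 2,2,6-trimethyl-4H-1,3-dioxin-4-one; 12 (3S)-3-[(tert-butyldimethylsilyl)oxy]-N-methoxy-N-methylbutanamide
Product: 15 6-[(4S)-4-[(tert-butyldimethylsilyl)oxy]-2-oxopentyl]-2,2-dimethyl-4H-1,3-dioxin-4-one, via lithium dienolate 14 (not isolated)
Conditions: LiN(SiMe3)2, THF, −78 °C; then 12, −78 to −20 °C; then AcOH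
Reagents that add atoms: none
Why: Claisen-type γ-acylation of lithium dienolate 14 by the Weinreb amide, whose N-methoxy group holds the addition product as a chelate until the quench, so that double addition and proton transfer from the acidic β-keto-dioxinone are suppressed.

Step 10
Reactants: 15 6-[(4S)-4-[(tert-butyldimethylsilyl)oxy]-2-oxopentyl]-2,2-dimethyl-4H-1,3-dioxin-4-one
Product: 17 6-[(2S)-2-[(tert-butyldimethylsilyl)oxy]propyl]-4-hydroxy-2H-pyran-2-one, via acylketene 16 (not isolated)
Conditions: toluene, 110 °C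
Reagents that add atoms: none
Why: Thermal retro-[4+2] loss of acetone from the dioxinone gives acylketene 16, which is trapped by the enol oxygen of the neighbouring ketone (intramolecular addition to the ketene, 6-exo-dig) to give the 4-hydroxy-2-pyrone under neutral conditions that leave silyl ether and stereocentre untouched.

Step 11
Reactants: 9 6-[(2R,3R)-3-[(tert-butyldimethylsilyl)oxy]butan-2-yl]-2,4-dihydroxy-5-methylbenzaldehyde; 17 6-[(2S)-2-[(tert-butyldimethylsilyl)oxy]propyl]-4-hydroxy-2H-pyran-2-one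
Product: 21 7-hydroxy-5-[(2R,3R)-3-hydroxybutan-2-yl]-6-methyl-3-[(2S)-2-methyl-4-oxo-3,4-dihydro-2H-pyran-6-yl]-2H-chromen-2-one, via arylidenepyrandione 18 (not isolated), via bis-silyl coumarin diketone 19 (not isolated), via hydroxy diketone 20 (not isolated)
Conditions: piperidine (0.2 equiv), AcOH (0.2 equiv), EtOH, 70 °C; then aq HCl (to 1 M), 45 °C
Reagents that add atoms: none
Why: Piperidinium acetate condenses the aldehyde of 9 with the nucleophilic C3 of pyrone 17 (Knoevenagel) to 18, whose lactone carbonyl is attacked by the neighbouring phenol (6-exo-trig acyl transfer), so that the coumarin lactone closes while the pyrone ring opens to the 1,3-diketone 19. This Knoevenagel/translactonisation is the known route from salicylaldehydes and 4-hydroxy-6-methyl-2-pyrone to 3-acetoacetylcoumarins, and the acid stage is the standard cyclodehydration of δ-hydroxy-β-diketones to 2,3-dihydro-4H-pyran-4-ones. Acid removes both silyl ethers, and in 20 the freed chain hydroxyl adds to the coumarin-bound carbonyl (6-exo-trig hemiketalisation, the only ring size within reach because the hydroxyl is β to the second carbonyl) and water is lost to give the vinylogous ester ring. No stereocentre is created: C2 of the pyranone is the carbinol carbon of (S)-3-hydroxybutanoate, whose C–O bond is never broken, and the (2R,3R) side chain is a spectator. The step needs condensation at pyrone C3 without a second pyrone adding to 18, which the ortho phenol secures by intercepting 18 intramolecularly, helped by the shielding alkyl group next to the aldehyde. It also needs closure through the retained oxygen without β-elimination of the hydroxy ketone, which would racemise C2 through a dienone, and this is secured by the enolised 1,3-diketone, which disfavours enolisation toward the carbinol, and by the mild acid.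

**Compound list**
1 | 1,3-bis(benzyloxy)-5-bromobenzene | Brc1cc(OCc2ccccc2)cc(OCc2ccccc2)c1 | starting material
2 | 2,4-bis(benzyloxy)-6-bromobenzaldehyde | O=Cc1c(Br)cc(OCc2ccccc2)cc1OCc1ccccc1 | intermediate
3 | 1,5-bis(benzyloxy)-3-bromo-2-methylbenzene | Cc1c(Br)cc(OCc2ccccc2)cc1OCc1ccccc1 | intermediate
4 | (2R,3R)-2,3-epoxybutane (trans-2,3-dimethyloxirane) | C[C@H]1O[C@@H]1C | starting material
5 | [3,5-bis(benzyloxy)-2-methylphenyl]magnesium bromide | Cc1c([Mg]Br)cc(OCc2ccccc2)cc1OCc1ccccc1 | intermediate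
6 | (2R,3R)-3-[3,5-bis(benzyloxy)-2-methylphenyl]butan-2-ol | Cc1c(OCc2ccccc2)cc(OCc2ccccc2)cc1[C@@H](C)[C@@H](C)O | intermediate
7 | tert-butyl{[(2R,3R)-3-[3,5-bis(benzyloxy)-2-methylphenyl]butan-2-yl]oxy}dimethylsilane | Cc1c(OCc2ccccc2)cc(OCc2ccccc2)cc1[C@@H](C)[C@@H](C)O[Si](C)(C)C(C)(C)C | intermediate
8 | 2,4-bis(benzyloxy)-6-[(2R,3R)-3-[(tert-butyldimethylsilyl)oxy]butan-2-yl]-5-methylbenzaldehyde | Cc1c(OCc2ccccc2)cc(OCc2ccccc2)c(C=O)c1[C@@H](C)[C@@H](C)O[Si](C)(C)C(C)(C)C | intermediate
9 | 6-[(2R,3R)-3-[(tert-butyldimethylsilyl)oxy]butan-2-yl]-2,4-dihydroxy-5-methylbenzaldehyde | Cc1c(O)cc(O)c(C=O)c1[C@@H](C)[C@@H](C)O[Si](C)(C)C(C)(C)C | intermediate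
10 | methyl (S)-3-hydroxybutanoate | C[C@H](O)CC(=O)OC | starting material
11 | methyl (3S)-3-[(tert-butyldimethylsilyl)oxy]butanoate | C[C@H](O[Si](C)(C)C(C)(C)C)CC(=O)OC | intermediate
12 | (3S)-3-[(tert-butyldimethylsilyl)oxy]-N-methoxy-N-methylbutanamide | C[C@H](O[Si](C)(C)C(C)(C)C)CC(=O)N(C)OC | intermediate
13 | 2,2,6-trimethyl-4H-1,3-dioxin-4-one | CC1=CC(=O)OC(C)(C)O1 | starting material
14 | lithium 2,2-dimethyl-6-methylidene-6H-1,3-dioxin-4-olate (dienolate of 13) | C=C1C=C(O[Li])OC(C)(C)O1 | intermediate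
15 | 6-[(4S)-4-[(tert-butyldimethylsilyl)oxy]-2-oxopentyl]-2,2-dimethyl-4H-1,3-dioxin-4-one | C[C@H](O[Si](C)(C)C(C)(C)C)CC(=O)CC1=CC(=O)OC(C)(C)O1 | intermediate
16 | (7S)-7-[(tert-butyldimethylsilyl)oxy]-3,5-dioxooct-1-en-1-one (acylketene) | C[C@H](O[Si](C)(C)C(C)(C)C)CC(=O)CC(=O)C=C=O | intermediate
17 | 6-[(2S)-2-[(tert-butyldimethylsilyl)oxy]propyl]-4-hydroxy-2H-pyran-2-one | C[C@H](O[Si](C)(C)C(C)(C)C)CC1=CC(O)=CC(=O)O1 | intermediate
18 | 3-({6-[(2R,3R)-3-[(tert-butyldimethylsilyl)oxy]butan-2-yl]-2,4-dihydroxy-5-methylphenyl}methylidene)-6-[(2S)-2-[(tert-butyldimethylsilyl)oxy]propyl]-2H-pyran-2,4(3H)-dione | Cc1c(O)cc(O)c(C=C2C(=O)C=C(C[C@H](C)O[Si](C)(C)C(C)(C)C)OC2=O)c1[C@@H](C)[C@@H](C)O[Si](C)(C)C(C)(C)C | intermediate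
19 | 5-[(2R,3R)-3-[(tert-butyldimethylsilyl)oxy]butan-2-yl]-3-[(5S)-5-[(tert-butyldimethylsilyl)oxy]-3-oxohexanoyl]-7-hydroxy-6-methyl-2H-chromen-2-one | Cc1c(O)cc2oc(=O)c(C(=O)CC(=O)C[C@H](C)O[Si](C)(C)C(C)(C)C)cc2c1[C@@H](C)[C@@H](C)O[Si](C)(C)C(C)(C)C | intermediate
20 | 7-hydroxy-5-[(2R,3R)-3-hydroxybutan-2-yl]-3-[(5S)-5-hydroxy-3-oxohexanoyl]-6-methyl-2H-chromen-2-one | Cc1c(O)cc2oc(=O)c(C(=O)CC(=O)C[C@H](C)O)cc2c1[C@@H](C)[C@@H](C)O | intermediate
21 | 7-hydroxy-5-[(2R,3R)-3-hydroxybutan-2-yl]-6-methyl-3-[(2S)-2-methyl-4-oxo-3,4-dihydro-2H-pyran-6-yl]-2H-chromen-2-one | Cc1c(O)cc2oc(=O)c(C3=CC(=O)C[C@H](C)O3)cc2c1[C@@H](C)[C@@H](C)O | target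

**Step count**
Total: 11 steps. Longest linear sequence: 7 steps (steps 1 to 6 and 11); the pyrone branch contributes 4 steps (7 to 10) before the union.

**Steps most likely to fail**

Step 11. The condensation may stall at the doubly ortho-flanked, hydrogen-bonded aldehyde, a second pyrone may add to the arylidene before the phenol translactonises, or the tricarbonyl chain may suffer retro-Claisen cleavage on prolonged heating. The fallback sets out from 9 (with 12) and comes back at 20, and thus 21; it closes the coumarin first with a simple β-keto ester and then grows the chain by a ketone Claisen acylation. Knoevenagel condensation of 9 with ethyl acetoacetate (piperidine cat., EtOH) should give the 3-acetyl-7-hydroxycoumarin F1. TBSCl and imidazole should convert it to the 7-silyl ether F2. LiN(SiMe3)2 (THF, −78 °C) should form the lithium enolate F3 of the methyl ketone, which is C-acylated by Weinreb amide 12 to the tris-silyl diketone F4. HCl in EtOH then removes the three silyl groups to give 20, which cyclodehydrates to 21 as in step 11.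

Step 3. The ortho-methyl aryl nucleophile may open the secondary epoxide carbon too slowly, so that magnesium-halide-induced halohydrin formation or rearrangement of the volatile epoxide takes over. The fallback sets out from 1 (with 4) and comes back at 7; it opens the epoxide with the unhindered aryl group and installs the ring methyl afterwards. Magnesium insertion into 1 gives [3,5-bis(benzyloxy)phenyl]magnesium bromide F5, which should open 4 under the same copper catalysis to (2R,3R)-3-[3,5-bis(benzyloxy)phenyl]butan-2-ol F6. Silylation (TBSOTf, 2,6-lutidine) gives the silyl ether F7. N-Bromosuccinimide (MeCN, 0 °C) should brominate one of the two equivalent positions flanking the side chain, para to a benzyloxy group, to give the aryl bromide F8. Bromine–lithium exchange (n-BuLi, THF, −78 °C) to the aryllithium F9 and quench with MeI returns to 7.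

Step 5. The Lewis acid may strip the silyl ether or the ortho benzyl ether, or the electrophile may enter between the two ethers. The fallback sets out from 7 and comes back at 8; it replaces the Friedel–Crafts formylation by halogenation and metalation. N-Bromosuccinimide (MeCN, 0 °C) should brominate para to the benzyloxy group at the free position next to the side chain to give the aryl bromide F10. Bromine–lithium exchange (n-BuLi, THF, −78 °C) to the aryllithium F11 and quench with DMF, then H2O, returns to 8.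

**Further compounds**
F1 | step 11 | 3-acetyl-5-[(2R,3R)-3-[(tert-butyldimethylsilyl)oxy]butan-2-yl]-7-hydroxy-6-methyl-2H-chromen-2-one | Cc1c(O)cc2oc(=O)c(C(C)=O)cc2c1[C@@H](C)[C@@H](C)O[Si](C)(C)C(C)(C)C
F2 | step 11 | 3-acetyl-7-[(tert-butyldimethylsilyl)oxy]-5-[(2R,3R)-3-[(tert-butyldimethylsilyl)oxy]butan-2-yl]-6-methyl-2H-chromen-2-one | Cc1c(O[Si](C)(C)C(C)(C)C)cc2oc(=O)c(C(C)=O)cc2c1[C@@H](C)[C@@H](C)O[Si](C)(C)C(C)(C)C
F3 | step 11 | lithium enolate of F2 (lithium 1-(coumarin-3-yl)ethen-1-olate) | Cc1c(O[Si](C)(C)C(C)(C)C)cc2oc(=O)c(C(=C)O[Li])cc2c1[C@@H](C)[C@@H](C)O[Si](C)(C)C(C)(C)C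
F4 | step 11 | 7-[(tert-butyldimethylsilyl)oxy]-5-[(2R,3R)-3-[(tert-butyldimethylsilyl)oxy]butan-2-yl]-3-[(5S)-5-[(tert-butyldimethylsilyl)oxy]-3-oxohexanoyl]-6-methyl-2H-chromen-2-one | Cc1c(O[Si](C)(C)C(C)(C)C)cc2oc(=O)c(C(=O)CC(=O)C[C@H](C)O[Si](C)(C)C(C)(C)C)cc2c1[C@@H](C)[C@@H](C)O[Si](C)(C)C(C)(C)C
F5 | step 3 | [3,5-bis(benzyloxy)phenyl]magnesium bromide | Br[Mg]c1cc(OCc2ccccc2)cc(OCc2ccccc2)c1
F6 | step 3 | (2R,3R)-3-[3,5-bis(benzyloxy)phenyl]butan-2-ol | c1c(OCc2ccccc2)cc(OCc2ccccc2)cc1[C@@H](C)[C@@H](C)O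
F7 | step 3 | tert-butyl{[(2R,3R)-3-[3,5-bis(benzyloxy)phenyl]butan-2-yl]oxy}dimethylsilane | c1c(OCc2ccccc2)cc(OCc2ccccc2)cc1[C@@H](C)[C@@H](C)O[Si](C)(C)C(C)(C)C
F8 | step 3 | tert-butyl{[(2R,3R)-3-[3,5-bis(benzyloxy)-2-bromophenyl]butan-2-yl]oxy}dimethylsilane | Brc1c(OCc2ccccc2)cc(OCc2ccccc2)cc1[C@@H](C)[C@@H](C)O[Si](C)(C)C(C)(C)C
F9 | step 3 | {2,4-bis(benzyloxy)-6-[(2R,3R)-3-[(tert-butyldimethylsilyl)oxy]butan-2-yl]phenyl}lithium | [Li]c1c(OCc2ccccc2)cc(OCc2ccccc2)cc1[C@@H](C)[C@@H](C)O[Si](C)(C)C(C)(C)C
F10 | step 5 | tert-butyl{[(2R,3R)-3-[3,5-bis(benzyloxy)-2-bromo-6-methylphenyl]butan-2-yl]oxy}dimethylsilane | Cc1c(OCc2ccccc2)cc(OCc2ccccc2)c(Br)c1[C@@H](C)[C@@H](C)O[Si](C)(C)C(C)(C)C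
F11 | step 5 | {4,6-bis(benzyloxy)-2-[(2R,3R)-3-[(tert-butyldimethylsilyl)oxy]butan-2-yl]-3-methylphenyl}lithium | Cc1c(OCc2ccccc2)cc(OCc2ccccc2)c([Li])c1[C@@H](C)[C@@H](C)O[Si](C)(C)C(C)(C)C
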